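(Readings and results were generated by integration with constants of no real substance, and the scatter is random.)

I kept one unit throughout, the fraction of a charge, and read these flasks in it.

| flask | substrate | coupling partner | catalyst | time |
|---|---|---|---|---|
| south-east | 0.300 M | 0.240 M | 6.00 × 10⁻⁴ M |  |
| south-west | 0.180 M | 0.120 M | 6.00 × 10⁻⁴ M |  |
| north-east | 0.300 M | 0.480 M | 6.00 × 10⁻⁴ M |  |
| north | 0.300 M | 0.240 M | 9.00 × 10⁻⁴ M |  |
| west | 0.300 M | 0.240 M | 0.00150 M | 20 h |

- south-east run (time / h: [substrate] / M): 0.72: 0.2847; 2.2: 0.2595; 4.2: 0.2337; 6.6: 0.2132; 9.4: 0.2067; 13: 0.1929; 16: 0.1894; 20: 0.1882
- south-west run (time / h: [substrate] / M): 0.72: 0.1734; 2.2: 0.1625; 4.2: 0.1515; 6.6: 0.1427; 9.4: 0.1359; 13: 0.1333; 16: 0.1284; 20: 0.1301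
- north-east run (time / h: [substrate] / M): 0.72: 0.2667; 2.2: 0.2208; 4.2: 0.1749; 6.6: 0.1416; 9.4: 0.1154; 13: 0.1072; 16: 0.0962; 20: 0.0914
- north run (time / h: [substrate] / M): 0.72: 0.2737; 2.2: 0.2391; 4.2: 0.2111; 6.6: 0.1925; 9.4: 0.1715; 13: 0.1659; 16: 0.1636; 20: 0.1618

(standard deviation of a reading: 0.002 M)

* apparent order in [catalyst] of the starting rate, round the charge of the south-east run (the rate where two percent of its substrate have turned into product)
* apparent order in [coupling partner] of the starting rate, round the charge of the south-east run (the rate where two percent of its substrate have turned into product)
* substrate in the west run at 20 h, as a share of the substrate charged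
* which of these the readings show (the second partner is lost by itself / the substrate is lost by itself / the catalyst rests as a dimer)

- Overall: substrate + coupling partner -> product, with catalyst as catalyst.
- Constant volume, constant temperature.
- What is held in complexes is read along with the free species.
- "The second partner" is coupling partner.
- An order is taken over about fifteen percent of the charge, up and down.

The row to read aloud is the last one, at 20 h. In the south-east run, substrate stood at 62.7% of its charge, and over the last interval it fell by 0.400%, less than the scatter of 0.667%. The coupling partner is the limiting reagent of that run, yet one-to-one coupling allows substrate down to 20.0%, so much of the partner had not reached product.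

I therefore put one number on each run, the capture share: the fraction of the partner charge that had become product by 20 h, which is substrate turned over partner charged. It came to 0.466 in south-east, 0.416 in south-west, 0.435 in north-east and 0.576 in north.

The first three lie within 0.0500 of one another, although their partner charges span a factor of 4.00 and the south-west substrate charge is 60.0% of the south-east one. So I read a partner that wastes itself at a steady proportion, in a loss competing with coupling. The south-east substrate stalled well above what coupling allows, and that speaks against a substrate lost by itself.

The readings at 2.2 h gave the orders. North turned 1.50 times what south-east turned, which reads as order 1.01 in catalyst, far from the 0.5 that goes with a dimer resting state. North-east against south-east reads as order 0.968 in partner.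

Coupling therefore scaled with catalyst, and the north share stood above the south-east one, which reads as a loss that did not scale with it. That suggested a better carrier: the capture odds, partner coupled per partner not coupled by 20 h, 0.872 in south-east. North tested it, with odds of 1.36, or 1.56 times as much on 1.50 times the catalyst. For the west run I scaled the odds with catalyst to 2.18, a capture share of 0.686, which I reckoned to leave 45.2% of the substrate at 20 h.

The forecast, whose numbers differ a little from mine, gave 0.97, 1, 46% and "the second partner is lost by itself", the last on the ground that “consumed substrate scales with the partner charge”.

The flask gave orders of 1.0 in catalyst and 1.1 in partner, 45.2% of the substrate left, and "the second partner is lost by itself".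

    catalyst + substrate ⇌ catalyst-substrate complex, settled at all times (6.660 M⁻¹)
    catalyst-substrate complex + coupling partner → product + catalyst (249.1 M⁻¹ h⁻¹)
    coupling partner → lost reagent (0.09864 h⁻¹)

The west result means a capture share of 0.685, so odds of 2.17, which is 2.49 times the south-east odds on 2.50 times the catalyst. The west run repeated without the step from coupling partner to lost reagent proves the reason: that step holds substrate at 45.2% of its charge instead of 23.4%. In the repeat without that step the capture share at 20 h is 0.958.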